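Remark: the target has no stereocentre. Locants C2–C8a (rings A and C) and C1'–C6' (ring B) are those of the isoflavone, while names of bicyclic ring B precursors use chromene locants. Compounds 4 and 15 are taken as purchasable.

## Analysis of the target

Kanzonol T (26, C25H26O7) is an isoflavone. Ring A carries hydroxyls at C5 and C7 and a 3-hydroxy-3-methylbutyl chain at C6 between them. Ring C is the 4-pyranone with an unsubstituted C2. Ring B is bonded to C3 through C1', has a free hydroxyl at C2', and is fused at C3'–C4' to a 2,2-dimethyl-2H-pyran whose oxygen sits on C4'.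

The molecule has no stereocentre, so any centre made on the way only has to be removable. The sensitive groups are:
- the tertiary alcohol, which ionises in acid and could then close onto a flanking phenol or dehydrate;
- the chromene double bond, which rules out hydrogenation and strong electrophiles;
- three phenols, which are open to oxidation;
- C2 of the chromone, which is open to nucleophiles.

The difficulty is regiochemical. The chain must sit at C6 and not at the electronically similar C8. Ring B must carry its hydroxyl ortho to the C3–C1' bond and the pyran oxygen one position further on. The C3–C1' bond is flanked by an ortho oxygen on one side and a carbonyl on the other.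

The strategy rests on the array C4(=O)–C3–C1'–C2'(–O). If ring B is read as the enol form of a cyclic enone, this is a 1,4-dicarbonyl unit, the retron of an acyl anion conjugate addition. Ring B with its pyran is then the aromatised form of the condensation product of 11 and 12, in which the two oxygens are already differentiated.

## Retrosynthetic reasoning

**26 to 24.** The two acetal C–O bonds on the C5 and C7 oxygens are cut last. These phenols have to stay masked through a lithiation, through an etherification in which only one phenol may react, through the carbene step and through an oxidation. Methoxymethyl ethers serve all four and fall under acid mild enough for the tertiary alcohol and the chromene.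

**24 to 22.** Four hydrogens are added back: two across C2–C3 of ring C and two on ring B, with the C2' phenol written as its keto tautomer. This turns the hindered aryl–C3 bond into a bond between two sp3 carbons, each alpha to a carbonyl, so 22 is a 1,4-diketone. The forward step has to dehydrogenate both rings under non-basic conditions, and both stereocentres of 22 vanish in it.

**22 to 21.** The C3–C4 bond is cut. This is the only cut that matches the natural polarity of an acyl anion and an enone beta-carbon, closes a six-membered ring, and uses catalysis known for this tether. A cut at C3–C1' would instead need a cross-coupling between two ortho-oxygenated partners. The gain is that 21 is a simple ether of two fragments of similar size. The forward reaction must make the aldehyde carbon nucleophilic and direct it to the exocyclic alkene carbon only.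

**21 to 10 and 20.** The aryl ether bond O1–C2 is cut. It joins a salicylaldehyde phenol to a primary allylic alcohol, which is a dehydrative etherification with no selectivity problem, since the only other hydroxyl is tertiary.

**20 back to 14 and 15, then 14 to 11 and 12.** The exocyclic C=C of 20 (through 19 and 17) is an aldol condensation between C6 of the vinylogous ester 14 and the two-carbon aldehyde 15. Compound 14 is cut at its C–C and C–O bonds to the pyran, giving 11 and 12. In 14 one oxygen of the dione is locked in the pyran and the other remains the ketone, so the later C2' hydroxyl and the C4' ether oxygen cannot be confused. The carbon next to the ketone becomes C1'.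

**10 back to 1 and 4.** The formyl group of 10 is removed to give the symmetric phenol 8, whose two ortho positions are equivalent and whose para position is blocked. The C–O bond of that phenol is cut back to a C–H bond in 6 (through the boronate 7). In 6 this is the only ring C–H not ortho to a substituent, so a sterically governed borylation can find it. The oxygen is introduced in this way and not carried as a halogen, because a ring halogen would exchange with the alkyllithium needed for the next cut. The aryl–CH2 bond of 6 is cut to the aryllithium 5, from 3, and the oxetane 4, which delivers the chain with its tertiary alcohol in one step. Compound 3 comes from 1.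

## Alternatives that were turned down

**Alternative 1:** Ring A is cut at C7–C8 and C5–C6 and grown last onto a finished pyranone.
- Forward key step: a lithium amide deprotonates the 2-methyl group of the pyranone ester A2 (methyl 5-[5-(methoxymethoxy)-2,2-dimethyl-2H-chromen-6-yl]-2-methyl-4-oxo-4H-pyran-3-carboxylate). The anion attacks the carbonyl of the lactone A3 (6,6-dimethyltetrahydro-2H-pyran-2-one). The ketone released on ring opening condenses through its far alpha-carbon with the ester, which would give A1 (Kanzonol T 2'-O-methoxymethyl ether) with ring A aromatic.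
- For it: the chain can only end at C6, because its carbon is the alpha-carbon of A3. Both ring A hydroxyls appear free and at the right oxidation level, the tertiary alcohol is the lactone oxygen, and no dehydrogenation follows. On redox economy and on ring A protecting groups it is stronger than the chosen plan.
- Against it: A2 is itself demanding. It is a fully substituted pyranone that already holds ring B, and its aryl–C3 bond would need a cross-coupling beside a carbonyl and an ortho acetal. The strong base must choose between the methyl group, the acidic C–H next to the ring oxygen of A2 and its electrophilic ring positions. After the first addition the CH2 between the pyranone and the new ketone is the most acidic site, whereas ring closure needs the enolate on the other side. Over-addition to the ketone is a further risk.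
- Comparison: the chosen route forms its one hard C–C bond catalytically, from two fragments that each take four steps from cheap materials, and pays for this with a late double dehydrogenation.

**Alternative 2:** Only ring A is disconnected, into a four-carbon and a two-carbon unit.
- Forward key step: heating the cyclobutenone A5 (2-[3-(tert-butyldimethylsilyloxy)-3-methylbutyl]-3-ethoxycyclobut-2-en-1-one) with the siloxyalkyne A6 ((triisopropylsilyloxy)ethyne) should open A5 to a vinylketene, which adds to A6 in a 2+2 sense. Ring opening of the adduct and six-electron closure would give the phenol A4 (4-[3-(tert-butyldimethylsilyloxy)-3-methylbutyl]-3-ethoxy-5-(triisopropylsilyloxy)phenol).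
- For it: the substitution pattern is dictated by the mechanism, no reagent is needed, and only the future O1 is free. In regiochemical certainty it is at least as strong as any aromatic substitution.
- Against it: A4 is no more than a counterpart of phenol 8, and the isoflavone would still have to be built from it by another key disconnection. A5 needs several steps. The ethyl ether of A4 sits on an oxygen that must end as a free hydroxyl, and it cannot be cleaved late without a strong Lewis acid that the chromene and the tertiary alcohol would not survive. Differentiating the two flanking oxygens is also unnecessary, since both end as hydroxyls.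
- Comparison: the chosen route reaches the same ring A pattern in three steps from 1 by using the symmetry of the ring, so the cycloaddition buys nothing here.

**Alternative 3:** Both oxygen heterocycles are opened at their C–O bonds, O1–C2 of ring C and the O–C bond to the dimethyl-substituted carbon of the pyran.
- Forward key step: the precursor is the enone A8 (1-[2-hydroxy-5-(3-hydroxy-3-methylbutyl)-4,6-bis(methoxymethoxy)phenyl]-2-[4-hydroxy-2-(methoxymethoxy)-3-(3-methylbut-2-en-1-yl)phenyl]prop-2-en-1-one). A divalent palladium carboxylate under dioxygen would add the ring A phenol to the terminal alkene carbon and the ring B phenol to the dimethyl-substituted carbon of the prenyl group, each followed by beta-hydride elimination, to give A7 (Kanzonol T 5,7,2'-tris(methoxymethyl) ether).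
- For it: chromone and chromene arise at their final oxidation level in one catalytic aerobic step, the oxygen pattern of ring B is fixed by which phenol is protected, and A7 needs only deprotection. In redox economy and brevity of the endgame it is stronger than the chosen plan.
- Against it: the step makes no C–C bond. The C3–C4 and C3–C1' bonds would have to come from an acylation of an acid-sensitive, acetal-protected ring A followed by alpha-methylenation. A8 is an alpha-aryl vinyl ketone with an ortho phenol, and it should close by oxa-Michael addition or oligomerise before palladium intervenes, so the oxidative cyclisation becomes in practice a dehydrogenation. The trisubstituted prenyl alkene reacts slowly and may close 5-exo to a dihydrobenzofuran. Ring B needs a regioselective prenylation between two oxygens.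
- Comparison: the chosen route makes the O–C bonds by simple reactions (steps 5 and 9) and keeps its key step for the C–C bond that is hardest to form.

Key step: step 10

## Route

Step 1
Reactants: 1 resorcinol (benzene-1,3-diol)
Product: 3 1,3-bis(methoxymethoxy)benzene, via mono(methoxymethyl) ether 2 (not isolated)
Conditions: MOMCl (2.5 equiv), i-Pr2NEt, CH2Cl2, 0 °C → rt
Reagents that add atoms: chloromethyl methyl ether, COCCl
Why: Williamson-type O-alkylation of both phenols by the reactive alpha-chloro ether under amine base; the acetal ethers are chosen because they direct the lithiation of step 2 and are removed by mild acid at the end.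

Step 2
Reactants: 3 1,3-bis(methoxymethoxy)benzene; 4 2,2-dimethyloxetane
Product: 6 4-[2,6-bis(methoxymethoxy)phenyl]-2-methylbutan-2-ol, via aryllithium 5 (not isolated)
Conditions: n-BuLi, THF, 0 °C; then 4, BF3·OEt2, −78 °C; then H2O
Reagents that add atoms: none
Why: Directed ortho-metalation removes the proton between the two acetal oxygens, which chelate lithium cooperatively. The aryllithium then opens the BF3-activated oxetane by SN2 attack at its unsubstituted CH2 carbon, away from the quaternary carbon, so the chain arrives with its tertiary hydroxyl in place.

Step 3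
Reactants: 6 4-[2,6-bis(methoxymethoxy)phenyl]-2-methylbutan-2-ol
Product: 8 4-(3-hydroxy-3-methylbutyl)-3,5-bis(methoxymethoxy)phenol, via aryl pinacolboronate 7 (not isolated)
Conditions: [Ir(OMe)(cod)]2 (1.5 mol %), 4,4'-di-tert-butyl-2,2'-bipyridine (3 mol %), B2pin2, THF, 80 °C; then 30% aq H2O2, aq NaOH, 0 °C → rt
Reagents that add atoms: hydrogen peroxide, OO
Why: Iridium-catalysed aromatic C–H borylation is governed by sterics and should select the only ring hydrogen that has no ortho substituent, para to the chain. Oxidation of the C–B bond then gives the phenol at that carbon, and any borate formed on the tertiary hydroxyl is hydrolysed in the same work-up.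

Step 4
Reactants: 8 4-(3-hydroxy-3-methylbutyl)-3,5-bis(methoxymethoxy)phenol
Product: 10 2-hydroxy-5-(3-hydroxy-3-methylbutyl)-4,6-bis(methoxymethoxy)benzaldehyde, via salicyl alcohol 9 (not isolated)
Conditions: MgCl2, Et3N, (CH2O)n, MeCN, 80 °C; then sat. aq NH4Cl
Reagents that add atoms: formaldehyde (as paraformaldehyde), C=O
Why: Casnati–Skattebøl ortho-formylation: the magnesium phenoxide delivers formaldehyde to the ortho carbon, and hydride transfer from the resulting benzylic alkoxide to a second formaldehyde gives the aldehyde. The two ortho positions of 8 are equivalent and the para position is blocked, so one isomer should form, under basic conditions that spare the acetals.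

Step 5
Reactants: 11 cyclohexane-1,3-dione; 12 3-methylbut-2-enal
Product: 14 2,2-dimethyl-7,8-dihydro-2H-chromen-5(6H)-one, via Knoevenagel dienone 13 (not isolated)
Conditions: ethylenediammonium diacetate (10 mol %), MeOH, rt → 50 °C
Reagents that add atoms: none
Why: Knoevenagel condensation gives a 1-oxatriene that closes by oxa-6π electrocyclisation to the 2H-pyran. One dione oxygen becomes the pyran oxygen and the other stays as the ketone, which fixes the oxygen pattern of ring B.

Step 6
Reactants: 14 2,2-dimethyl-7,8-dihydro-2H-chromen-5(6H)-one; 15 (tert-butyldimethylsilyloxy)acetaldehyde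
Product: 17 6-[2-(tert-butyldimethylsilyloxy)-1-hydroxyethyl]-2,2-dimethyl-7,8-dihydro-2H-chromen-5(6H)-one (diastereomer mixture), via lithium enolate 16 (not isolated)
Conditions: LDA, THF, −78 °C; then 15, −78 °C; then sat. aq NH4Cl
Reagents that add atoms: none
Why: Kinetic deprotonation of a vinylogous ester by a lithium amide occurs at the alpha-prime carbon (C6) and not at the gamma carbon, and the enolate adds to the aldehyde in an aldol addition. The two new stereocentres form without control and are removed in step 7.

Step 7
Reactants: 17 6-[2-(tert-butyldimethylsilyloxy)-1-hydroxyethyl]-2,2-dimethyl-7,8-dihydro-2H-chromen-5(6H)-one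
Product: 19 (E)-6-[2-(tert-butyldimethylsilyloxy)ethylidene]-2,2-dimethyl-7,8-dihydro-2H-chromen-5(6H)-one, via mesylate 18 (not isolated)
Conditions: MsCl, Et3N, CH2Cl2, 0 °C; then DBU, 0 °C → rt
Reagents that add atoms: none
Why: Sulfonylation of the secondary alcohol followed by E1cB elimination through the ketone enolate gives the exocyclic enone. The E isomer, with the vinyl hydrogen beside the carbonyl, is the usual thermodynamic outcome for 2-alkylidene cycloalkanones, and the geometry is not critical for step 10.

Step 8
Reactants: 19 (E)-6-[2-(tert-butyldimethylsilyloxy)ethylidene]-2,2-dimethyl-7,8-dihydro-2H-chromen-5(6H)-one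
Product: 20 (E)-6-(2-hydroxyethylidene)-2,2-dimethyl-7,8-dihydro-2H-chromen-5(6H)-one
Conditions: Bu4NF, AcOH, THF, 0 °C
Reagents that add atoms: none
Why: Fluoride cleaves the primary silyl ether; acetic acid buffers the alkoxide so that the gamma-hydroxy enone is not exposed to strong base.

Step 9
Reactants: 10 2-hydroxy-5-(3-hydroxy-3-methylbutyl)-4,6-bis(methoxymethoxy)benzaldehyde; 20 (E)-6-(2-hydroxyethylidene)-2,2-dimethyl-7,8-dihydro-2H-chromen-5(6H)-one
Product: 21 2-[(E)-2-(2,2-dimethyl-5-oxo-7,8-dihydro-2H-chromen-6(5H)-ylidene)ethoxy]-5-(3-hydroxy-3-methylbutyl)-4,6-bis(methoxymethoxy)benzaldehyde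
Conditions: PPh3, DIAD, THF, 0 °C → rt
Reagents that add atoms: none
Why: Mitsunobu etherification: the acidic, hydrogen-bonded salicylaldehyde phenol is the pronucleophile and displaces the phosphonium-activated primary allylic oxygen by SN2 at CH2. The tertiary alcohol of 10 is inert under these conditions and no stereocentre is involved.

Step 10
Reactants: 21 2-[(E)-2-(2,2-dimethyl-5-oxo-7,8-dihydro-2H-chromen-6(5H)-ylidene)ethoxy]-5-(3-hydroxy-3-methylbutyl)-4,6-bis(methoxymethoxy)benzaldehyde
Product: 22 3-(2,2-dimethyl-5-oxo-5,6,7,8-tetrahydro-2H-chromen-6-yl)-6-(3-hydroxy-3-methylbutyl)-5,7-bis(methoxymethoxy)chroman-4-one (diastereomer mixture)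
Conditions: 3-benzyl-5-(2-hydroxyethyl)-4-methylthiazolium chloride (20 mol %), Et3N, 1,4-dioxane, 70 °C, N2
Reagents that add atoms: none
Why: Et3N deprotonates the thiazolium salt to the carbene, which adds to the aldehyde of 21; proton transfer gives the Breslow intermediate, an acyl anion equivalent, whose carbon adds to the exocyclic beta-carbon of the enone, and protonation of the enolate and loss of the carbene give the 1,4-diketone 22. The closest known reaction type is the intramolecular Stetter reaction of O-tethered salicylaldehyde Michael acceptors to chroman-4-ones, including acceptors substituted at the alpha-carbon. Ring C closes 6-exo-trig: the new C3–C4 bond lies in a ring of six atoms (C4a, C4, C3, C2, O1, C8a) and the acceptor C=C stays outside it. C3 is set in the C–C bond formation and C1' in the protonation of the enolate; neither catalyst nor substrate offers useful control, so racemic diastereomers are expected, which is acceptable because both centres become sp2 in step 11. The step needs 1,4-addition to win over benzoin-type dimerisation and over attack on the ketone carbonyl: the two ortho oxygens hinder bimolecular acyloin formation, the tether puts only the beta-carbon within reach (attack on the ketone carbon would need an eight-membered ring), and the exocyclic alkylidene ketone is held s-cis and is a reactive acceptor despite the donation of the vinylogous ester. A weak amine base and moderate temperature are chosen so that the gamma-aryloxy enone is not deconjugated and the beta-aryloxy ketone of 22 is not opened by retro-oxa-Michael reaction.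

Step 11
Reactants: 22 3-(2,2-dimethyl-5-oxo-5,6,7,8-tetrahydro-2H-chromen-6-yl)-6-(3-hydroxy-3-methylbutyl)-5,7-bis(methoxymethoxy)chroman-4-one
Product: 24 3-(5-hydroxy-2,2-dimethyl-2H-chromen-6-yl)-6-(3-hydroxy-3-methylbutyl)-5,7-bis(methoxymethoxy)-4H-chromen-4-one, via isoflavanone phenol 23 (not isolated)
Conditions: DDQ (2.2 equiv), 1,4-dioxane, 80 °C
Reagents that add atoms: none
Why: Quinone dehydrogenation through enol formation and hydride abstraction: the carbocycle should lose one hydrogen pair and tautomerise to the phenol of ring B, and the chromanone should lose hydride from C2 of its enol and a proton to give the chromone. Ring B is expected to aromatise first because it has more enolisation pathways and the larger driving force, though either order gives 24. The acetals, the tertiary alcohol and the chromene are not hydride donors, and both stereocentres of 22 are erased.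

Step 12
Reactants: 24 3-(5-hydroxy-2,2-dimethyl-2H-chromen-6-yl)-6-(3-hydroxy-3-methylbutyl)-5,7-bis(methoxymethoxy)-4H-chromen-4-one
Product: 26 Kanzonol T, via 7-O-methoxymethyl ether 25 (not isolated)
Conditions: HCl (ca. 1 M) in MeOH, rt → 40 °C
Reagents that add atoms: none
Why: Acid-catalysed transacetalisation to methanol removes both acetals, the one on the C5 oxygen beside the carbonyl first. Dilute acid and low temperature are chosen so that the tertiary alcohol does not ionise and the chromene is untouched.

## Compound list

1 | resorcinol (benzene-1,3-diol) | Oc1cccc(O)c1 | starting material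
2 | 3-(methoxymethoxy)phenol | COCOc1cccc(O)c1 | intermediate
3 | 1,3-bis(methoxymethoxy)benzene | COCOc1cccc(OCOC)c1 | intermediate
4 | 2,2-dimethyloxetane | CC1(C)CCO1 | starting material
5 | 2,6-bis(methoxymethoxy)phenyllithium | [Li]c1c(OCOC)cccc1OCOC | intermediate
6 | 4-[2,6-bis(methoxymethoxy)phenyl]-2-methylbutan-2-ol | CC(C)(O)CCc1c(OCOC)cccc1OCOC | intermediate
7 | 4-[2,6-bis(methoxymethoxy)-4-(4,4,5,5-tetramethyl-1,3,2-dioxaborolan-2-yl)phenyl]-2-methylbutan-2-ol | CC(C)(O)CCc1c(OCOC)cc(B2OC(C)(C)C(C)(C)O2)cc1OCOC | intermediate
8 | 4-(3-hydroxy-3-methylbutyl)-3,5-bis(methoxymethoxy)phenol | CC(C)(O)CCc1c(OCOC)cc(O)cc1OCOC | intermediate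
9 | 2-(hydroxymethyl)-4-(3-hydroxy-3-methylbutyl)-3,5-bis(methoxymethoxy)phenol (present as its magnesium salt) | CC(C)(O)CCc1c(OCOC)cc(O)c(CO)c1OCOC | intermediate
10 | 2-hydroxy-5-(3-hydroxy-3-methylbutyl)-4,6-bis(methoxymethoxy)benzaldehyde | CC(C)(O)CCc1c(OCOC)cc(O)c(C=O)c1OCOC | intermediate
11 | cyclohexane-1,3-dione | O=C1CCCC(=O)C1 | starting material
12 | 3-methylbut-2-enal | CC(C)=CC=O | starting material
13 | 2-(3-methylbut-2-en-1-ylidene)cyclohexane-1,3-dione | CC(C)=CC=C1C(=O)CCCC1=O | intermediate
14 | 2,2-dimethyl-7,8-dihydro-2H-chromen-5(6H)-one | CC1(C)C=CC2=C(CCCC2=O)O1 | intermediate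
15 | (tert-butyldimethylsilyloxy)acetaldehyde | O=CCO[Si](C)(C)C(C)(C)C | starting material
16 | lithium 2,2-dimethyl-7,8-dihydro-2H-chromen-5-olate (enolate of 14) | CC1(C)C=CC2=C(CCC=C2O[Li])O1 | intermediate
17 | 6-[2-(tert-butyldimethylsilyloxy)-1-hydroxyethyl]-2,2-dimethyl-7,8-dihydro-2H-chromen-5(6H)-one (diastereomer mixture) | CC1(C)C=CC2=C(CCC(C(O)CO[Si](C)(C)C(C)(C)C)C2=O)O1 | intermediate
18 | 2-(tert-butyldimethylsilyloxy)-1-(2,2-dimethyl-5-oxo-5,6,7,8-tetrahydro-2H-chromen-6-yl)ethyl methanesulfonate | CC1(C)C=CC2=C(CCC(C(OS(C)(=O)=O)CO[Si](C)(C)C(C)(C)C)C2=O)O1 | intermediate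
19 | (E)-6-[2-(tert-butyldimethylsilyloxy)ethylidene]-2,2-dimethyl-7,8-dihydro-2H-chromen-5(6H)-one | CC(C)(C)[Si](C)(C)OC/C=C1\CCC2=C(C=CC(C)(C)O2)C1=O | intermediate
20 | (E)-6-(2-hydroxyethylidene)-2,2-dimethyl-7,8-dihydro-2H-chromen-5(6H)-one | OC/C=C1\CCC2=C(C=CC(C)(C)O2)C1=O | intermediate
21 | 2-[(E)-2-(2,2-dimethyl-5-oxo-7,8-dihydro-2H-chromen-6(5H)-ylidene)ethoxy]-5-(3-hydroxy-3-methylbutyl)-4,6-bis(methoxymethoxy)benzaldehyde | CC(C)(O)CCc1c(OCOC)cc(OC/C=C2\CCC3=C(C=CC(C)(C)O3)C2=O)c(C=O)c1OCOC | intermediate
22 | 3-(2,2-dimethyl-5-oxo-5,6,7,8-tetrahydro-2H-chromen-6-yl)-6-(3-hydroxy-3-methylbutyl)-5,7-bis(methoxymethoxy)chroman-4-one (diastereomer mixture) | CC(C)(O)CCc1c(OCOC)cc2OCC(C3CCC4=C(C=CC(C)(C)O4)C3=O)C(=O)c2c1OCOC | intermediate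
23 | 3-(5-hydroxy-2,2-dimethyl-2H-chromen-6-yl)-6-(3-hydroxy-3-methylbutyl)-5,7-bis(methoxymethoxy)chroman-4-one (racemic) | CC(C)(O)CCc1c(OCOC)cc2OCC(c3ccc4OC(C)(C)C=Cc4c3O)C(=O)c2c1OCOC | intermediate
24 | 3-(5-hydroxy-2,2-dimethyl-2H-chromen-6-yl)-6-(3-hydroxy-3-methylbutyl)-5,7-bis(methoxymethoxy)-4H-chromen-4-one | CC(C)(O)CCc1c(OCOC)cc2occ(-c3ccc4OC(C)(C)C=Cc4c3O)c(=O)c2c1OCOC | intermediate
25 | 5-hydroxy-3-(5-hydroxy-2,2-dimethyl-2H-chromen-6-yl)-6-(3-hydroxy-3-methylbutyl)-7-(methoxymethoxy)-4H-chromen-4-one | CC(C)(O)CCc1c(OCOC)cc2occ(-c3ccc4OC(C)(C)C=Cc4c3O)c(=O)c2c1O | intermediate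
26 | Kanzonol T, 5,7-dihydroxy-3-(5-hydroxy-2,2-dimethyl-2H-chromen-6-yl)-6-(3-hydroxy-3-methylbutyl)-4H-chromen-4-one | CC(C)(O)CCc1c(O)cc2occ(-c3ccc4c(c3O)C=CC(C)(C)O4)c(=O)c2c1O | target

## Step count and least certain steps

Total step count: 12. Longest linear sequence: 8 steps (steps 1–4 then 9–12, or steps 5–8 then 9–12).

**Step 10 (key step).** The aldehyde of 21 lies between two ortho oxygens and is electron-rich, so carbene addition and formation of the Breslow intermediate may be slow. The amine base could then deconjugate the gamma-aryloxy enone, or isomerise the alkylidene dienone towards an aromatic ring B, before the C–C bond forms. Fallback: from 21, a reductive radical closure in place of the umpolung. SmI2 in THF with t-BuOH at −78 °C should form the ketyl of the aldehyde, which adds 6-exo to the enone beta-carbon and gives the chroman-4-ol F1 as a diastereomer mixture. Oxidation of the secondary alcohol of F1 with Dess–Martin periodinane returns to the route at 22.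

**Step 11.** Three things could go wrong: over-oxidation of the electron-rich ring B phenol once it has formed (for instance oxidative closure of the C2' oxygen onto C2), incomplete dehydrogenation of ring C, or acid-induced cyclodehydration of the 1,4-diketone to a furan by the hydroquinone that accumulates. Fallback: from 22, the oxidation is done on preformed enol ethers. LiHMDS with Me3SiCl at −78 °C should give the tris(trimethylsilyl) derivative F2, with both ketones as silyl enol ethers and the tertiary hydroxyl silylated. Saegusa–Ito oxidation with Pd(OAc)2 in MeCN then desaturates C2–C3 and the carbocycle, whose dienone tautomerises to the phenol, giving the silyl ether F3. Under the conditions of step 12, F3 loses the silyl group together with the acetals and comes back to the route at 26.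

**Step 2.** The doubly chelated aryllithium 5 is a modest nucleophile, and the Lewis acid may ionise the oxetane at its quaternary carbon and isomerise or oligomerise it before it is attacked. Fallback: from 3, the aryllithium 5 is made as before, transmetalated with CuBr·SMe2 and alkylated with 1-bromo-3-methylbut-2-ene to give 1,3-bis(methoxymethoxy)-2-(3-methylbut-2-en-1-yl)benzene F4. Mukaiyama hydration of F4 (Co(acac)2, PhSiH3, O2, i-PrOH) places the hydroxyl on the more substituted alkene carbon and returns to the route at 6.

**Step 9.** The phosphonium-activated allylic alcohol could undergo base-induced 1,4-elimination with aromatisation of ring B, or conjugate addition of the phenoxide to the enone, instead of direct displacement. Fallback: from 20, Appel bromination (CBr4, PPh3, CH2Cl2, 0 °C) gives (E)-6-(2-bromoethylidene)-2,2-dimethyl-7,8-dihydro-2H-chromen-5(6H)-one F5. Williamson etherification of F5 with phenol 10 (K2CO3, acetone, rt) returns to the route at 21.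

## Further compounds

F1 | step 10 | 3-(2,2-dimethyl-5-oxo-5,6,7,8-tetrahydro-2H-chromen-6-yl)-6-(3-hydroxy-3-methylbutyl)-5,7-bis(methoxymethoxy)chroman-4-ol (diastereomer mixture) | CC(C)(O)CCc1c(OCOC)cc2OCC(C3CCC4=C(C=CC(C)(C)O4)C3=O)C(O)c2c1OCOC
F2 | step 11 | 2,2-dimethyl-6-{5,7-bis(methoxymethoxy)-6-[3-methyl-3-(trimethylsilyloxy)butyl]-4-(trimethylsilyloxy)-2H-chromen-3-yl}-5-(trimethylsilyloxy)-7,8-dihydro-2H-chromene | CC(C)(O[Si](C)(C)C)CCc1c(OCOC)cc2OCC(=C(O[Si](C)(C)C)c2c1OCOC)C1=C(O[Si](C)(C)C)C2=C(CC1)OC(C)(C)C=C2
F3 | step 11 | 3-(5-hydroxy-2,2-dimethyl-2H-chromen-6-yl)-5,7-bis(methoxymethoxy)-6-[3-methyl-3-(trimethylsilyloxy)butyl]-4H-chromen-4-one | CC(C)(O[Si](C)(C)C)CCc1c(OCOC)cc2occ(-c3ccc4OC(C)(C)C=Cc4c3O)c(=O)c2c1OCOC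
F4 | step 2 | 1,3-bis(methoxymethoxy)-2-(3-methylbut-2-en-1-yl)benzene | CC(C)=CCc1c(OCOC)cccc1OCOC
F5 | step 9 | (E)-6-(2-bromoethylidene)-2,2-dimethyl-7,8-dihydro-2H-chromen-5(6H)-one | BrC/C=C1\CCC2=C(C=CC(C)(C)O2)C1=O
A1 | alternative 1 | Kanzonol T 2'-O-methoxymethyl ether | CC(C)(O)CCc1c(O)cc2occ(-c3ccc4OC(C)(C)C=Cc4c3OCOC)c(=O)c2c1O
A2 | alternative 1 | methyl 5-[5-(methoxymethoxy)-2,2-dimethyl-2H-chromen-6-yl]-2-methyl-4-oxo-4H-pyran-3-carboxylate | COC(=O)c1c(C)occ(-c2ccc3OC(C)(C)C=Cc3c2OCOC)c1=O
A3 | alternative 1 | 6,6-dimethyltetrahydro-2H-pyran-2-one | CC1(C)CCCC(=O)O1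
A4 | alternative 2 | 4-[3-(tert-butyldimethylsilyloxy)-3-methylbutyl]-3-ethoxy-5-(triisopropylsilyloxy)phenol | CCOc1cc(O)cc(O[Si](C(C)C)(C(C)C)C(C)C)c1CCC(C)(C)O[Si](C)(C)C(C)(C)C
A5 | alternative 2 | 2-[3-(tert-butyldimethylsilyloxy)-3-methylbutyl]-3-ethoxycyclobut-2-en-1-one | CCOC1=C(CCC(C)(C)O[Si](C)(C)C(C)(C)C)C(=O)C1
A6 | alternative 2 | (triisopropylsilyloxy)ethyne | C#CO[Si](C(C)C)(C(C)C)C(C)C
A7 | alternative 3 | Kanzonol T 5,7,2'-tris(methoxymethyl) ether | CC(C)(O)CCc1c(OCOC)cc2occ(-c3ccc4OC(C)(C)C=Cc4c3OCOC)c(=O)c2c1OCOC
A8 | alternative 3 | 1-[2-hydroxy-5-(3-hydroxy-3-methylbutyl)-4,6-bis(methoxymethoxy)phenyl]-2-[4-hydroxy-2-(methoxymethoxy)-3-(3-methylbut-2-en-1-yl)phenyl]prop-2-en-1-one | CC(C)(O)CCc1c(OCOC)cc(O)c(C(=O)C(=C)c2ccc(O)c(CC=C(C)C)c2OCOC)c1OCOC
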